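**Plan**

The target is (2S)-5,7-dimethoxy-2-(4-methoxyphenyl)-6-prenylchromane (a 4'-methoxyflavan). The retrosynthesis cuts the aryl ether bond O1–C8a first, which opens ring C to an (S)-1,3-diarylpropan-1-ol, then the C6–prenyl bond, then the C2 carbinol back to a chalcone made by aldol union at C3–C4.
Forward: a Claisen–Schmidt condensation joins the two aryl fragments, a one-pot transfer hydrogenation saturates C3–C4 and sets C2, a directed lithiation between the two methoxy groups puts prenyl on C6, and an amide base closes ring C last.
Enabling feature: on ring A, C8 carries only hydrogen and lies between C7–OMe and C8a. A bromine on C8, the position that electrophilic substitution of a 2,4-dimethoxyphenyl ring delivers (so it is present in a commercial aldehyde), serves as a traceless activator.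
Loss of C8a–H and C8–Br gives the C8≡C8a aryne, and the C2 alkoxide on its three-carbon tether adds to C8a (cine-substitution). Oxygen thus reaches the ring A carbon meta to both methoxy groups, which direct substitution cannot address.
Stereochemistry: the only stereocenter, C2, comes from the (S,S)-TsDPEN ruthenium transfer hydrogenation. Its C–O bond is never broken afterwards.

Key step: step 4

Assumption: positions are numbered as in the 2-arylchromane skeleton (O1, C2–C4, C4a, C5–C8, C8a), and LiN(i-Pr)2 and LiTMP are used as preformed, titrated solutions.

**Route**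

Step 1
Reactants: 1 5-bromo-2,4-dimethoxybenzaldehyde; 2 1-(4-methoxyphenyl)ethan-1-one (4'-methoxyacetophenone)
Product: 3 (E)-3-(5-bromo-2,4-dimethoxyphenyl)-1-(4-methoxyphenyl)prop-2-en-1-one
Conditions: KOH (aq), EtOH, rt
Reagents that add atoms: none
Why: Claisen–Schmidt (crossed aldol) condensation, in which the aldehyde has no α-hydrogen and the ketone enolizes on one side only, so a single (E)-enone should form under thermodynamic control and no stereocenter is created.

Step 2
Reactants: 3 (E)-3-(5-bromo-2,4-dimethoxyphenyl)-1-(4-methoxyphenyl)prop-2-en-1-one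
Product: 5 (1S)-3-(5-bromo-2,4-dimethoxyphenyl)-1-(4-methoxyphenyl)propan-1-ol, via saturated ketone 4 (not isolated)
Conditions: RuCl[(S,S)-TsDPEN](p-cymene) (cat.), HCO2Na, MeOH/H2O, 60 °C
Reagents that add atoms: none
Why: Noyori–Ikariya asymmetric transfer hydrogenation in its one-pot enone mode, in which the ruthenium hydride first adds 1,4 to the chalcone and then reduces aryl ketone 4 through the outer-sphere six-membered transition state, where the CH–π contact between the anisyl ring and the p-cymene ligand of the (S,S) catalyst should direct hydride to the Re face and set C2 as (S); the aryl bromide is inert to this catalyst and the non-acidic formate medium should not ionize the p-methoxybenzylic alcohol.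

Step 3
Reactants: 5 (1S)-3-(5-bromo-2,4-dimethoxyphenyl)-1-(4-methoxyphenyl)propan-1-ol
Product: 7 (1S)-3-[5-bromo-2,4-dimethoxy-3-(3-methylbut-2-en-1-yl)phenyl]-1-(4-methoxyphenyl)propan-1-ol, via dilithio species 6 (not isolated)
Conditions: LiN(i-Pr)2 (2.3 equiv), THF, −78 °C; prenyl bromide, −78 to −40 °C; aq NH4Cl at −40 °C
Reagents that add atoms: prenyl bromide (1-bromo-3-methylbut-2-ene), CC(C)=CCBr
Why: Directed ortho-metalation followed by alkylation, in which at −78 °C the amide base should remove the ring proton flanked by the two methoxy groups (the future C6) in preference to the proton next to bromine, the lithium alkoxide masks the hydroxyl group, and the hindered aryllithium attacks the primary carbon of prenyl bromide (SN2) to give the linear prenyl group; the carbinol stereocenter is not involved.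

Step 4
Reactants: 7 (1S)-3-[5-bromo-2,4-dimethoxy-3-(3-methylbut-2-en-1-yl)phenyl]-1-(4-methoxyphenyl)propan-1-ol
Product: 10 (2S)-5,7-dimethoxy-2-(4-methoxyphenyl)-6-(3-methylbut-2-en-1-yl)chromane, via aryne alkoxide 8 (not isolated), via 8-lithiochromane 9 (not isolated)
Conditions: LiTMP (lithium 2,2,6,6-tetramethylpiperidide, 3 equiv), THF, −78 to 0 °C; aq NH4Cl
Reagents that add atoms: none
Why: LiTMP forms the lithium alkoxide and then removes the only proton left on ring A, C8a–H, which is acidified by the ortho bromine on C8; the 2-bromoaryllithium loses LiBr to give the C8≡C8a aryne 8, the tethered alkoxide adds to C8a to give aryllithium 9, and the quench protonates C8 (elimination–addition, a cine-substitution). The closest known reaction type is the amide-base aryne cyclization of 3-(3-haloaryl)propyl alkoxides and amides to chromans and tetrahydroquinolines, the intramolecular form of the classic conversion of 2-haloanisoles into meta-substituted anisoles. Ring C closes in a 6-exo-dig mode onto the in-plane aryne π bond; attack at C8 would need a meta-bridged seven-membered ring and is geometrically excluded, and the C7 methoxy group polarizes the aryne in the same sense, placing the developing anion on C8 next to it. No new stereocenter is formed: C2 was set in step 2 and neither its C–O nor its C–H bond is touched, so the (S) configuration should pass unchanged into the ring. The selectivity needed is deprotonation at C8a–H and not at the prenyl methylene on C6; the two flanking methoxy groups twist and shield that CH2 so that its anion would gain no benzylic stabilization, and LiTMP carries no hydrogen on the carbons next to nitrogen and is too hindered to reduce or add to the aryne before the intramolecular alkoxide does.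

**Compound list**

1 | 5-bromo-2,4-dimethoxybenzaldehyde | O=Cc1cc(Br)c(OC)cc1OC | starting material
2 | 1-(4-methoxyphenyl)ethan-1-one | CC(=O)c1ccc(OC)cc1 | starting material
3 | (E)-3-(5-bromo-2,4-dimethoxyphenyl)-1-(4-methoxyphenyl)prop-2-en-1-one | COc1ccc(C(=O)/C=C/c2cc(Br)c(OC)cc2OC)cc1 | intermediate
4 | 3-(5-bromo-2,4-dimethoxyphenyl)-1-(4-methoxyphenyl)propan-1-one (saturated ketone, not isolated) | COc1ccc(C(=O)CCc2cc(Br)c(OC)cc2OC)cc1 | intermediate
5 | (1S)-3-(5-bromo-2,4-dimethoxyphenyl)-1-(4-methoxyphenyl)propan-1-ol | COc1ccc([C@H](CCc2cc(Br)c(OC)cc2OC)O)cc1 | intermediate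
6 | lithium (1S)-3-(5-bromo-3-lithio-2,4-dimethoxyphenyl)-1-(4-methoxyphenyl)propan-1-olate (dilithio species, not isolated) | COc1ccc([C@H](CCc2cc(Br)c(OC)c([Li])c2OC)O[Li])cc1 | intermediate
7 | (1S)-3-[5-bromo-2,4-dimethoxy-3-(3-methylbut-2-en-1-yl)phenyl]-1-(4-methoxyphenyl)propan-1-ol | COc1ccc([C@H](CCc2cc(Br)c(OC)c(CC=C(C)C)c2OC)O)cc1 | intermediate
8 | lithium (1S)-3-[5,6-didehydro-2,4-dimethoxy-3-(3-methylbut-2-en-1-yl)phenyl]-1-(4-methoxyphenyl)propan-1-olate (aryne alkoxide, not isolated) | COc1ccc([C@H](CCC2=C(OC)C(CC=C(C)C)=C(OC)C#C2)O[Li])cc1 | intermediate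
9 | (2S)-8-lithio-5,7-dimethoxy-2-(4-methoxyphenyl)-6-(3-methylbut-2-en-1-yl)chromane (not isolated) | COc1ccc([C@@H]2CCc3c(c([Li])c(OC)c(CC=C(C)C)c3OC)O2)cc1 | intermediate
10 | (2S)-5,7-dimethoxy-2-(4-methoxyphenyl)-6-(3-methylbut-2-en-1-yl)chromane | COc1ccc([C@@H]2CCc3c(cc(OC)c(CC=C(C)C)c3OC)O2)cc1 | target

**Step count and risks**

Total step count: 4. Longest linear sequence: 4 steps (from 1 or 2).

Steps most likely to fail:

1. Step 4. The amide base may remove a proton from the prenyl methylene, which would lead to double-bond migration, or the aryne may be consumed by the external base before the alkoxide closes the ring. The fallback keeps the prenyl group out of the aryne step; it sets out from 5 and comes back at 10. Compound 5 is metalated as in step 3 (dilithio species 6) and quenched with 1,2-dibromo-1,1,2,2-tetrachloroethane to give (1S)-3-(3,5-dibromo-2,4-dimethoxyphenyl)-1-(4-methoxyphenyl)propan-1-ol F1. Treatment with LiN(i-Pr)2 in THF containing extra i-Pr2NH should close ring C by the same elimination–addition; the bromine between the methoxy groups has no ortho hydrogen and cannot eliminate, and the amine protonates the aryl anion to curb bromine scrambling. This should give (2S)-6-bromo-5,7-dimethoxy-2-(4-methoxyphenyl)chromane F2. Bromine–lithium exchange with n-BuLi in THF at −78 °C, followed by prenyl bromide, should then give 10.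

2. Step 3. Metalation may occur next to bromine instead of between the methoxy groups (premature aryne formation), or may stay incomplete. The fallback fixes the position by the halogen pattern instead of by deprotonation; it sets out from 2 and comes back at 7. Commercial 3,5-dibromo-2,4-dihydroxybenzaldehyde F3 is methylated (MeI, K2CO3, DMF) to 3,5-dibromo-2,4-dimethoxybenzaldehyde F4. Claisen–Schmidt condensation with 2 gives (E)-3-(3,5-dibromo-2,4-dimethoxyphenyl)-1-(4-methoxyphenyl)prop-2-en-1-one F5. The transfer hydrogenation of step 2, passing in the flask through 3-(3,5-dibromo-2,4-dimethoxyphenyl)-1-(4-methoxyphenyl)propan-1-one F6, should give the dibromo alcohol (1S)-3-(3,5-dibromo-2,4-dimethoxyphenyl)-1-(4-methoxyphenyl)propan-1-ol F1, the same compound as in the first fallback. Bromine–lithium exchange with n-BuLi (one equivalent for the hydroxyl group, one for exchange) in THF at −78 °C under equilibrating conditions should settle on the aryllithium flanked by the two methoxy groups, and prenyl bromide then gives 7.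

3. Step 2. The one-pot reduction may stall after the conjugate addition or branch to the allylic alcohol, and slow hydride transfer to the electron-rich anisyl ketone may erode conversion and facial selectivity. The fallback separates the two reductions and changes the source of asymmetric induction; it sets out from 3 and comes back at 5. Conjugate reduction of 3 with [CuH(PPh3)]6 (cat.) and a silane gives ketone 4, which is isolated. Reduction with BH3·SMe2 and (R)-2-methyl-CBS-oxazaborolidine in THF at −20 °C (Corey–Bakshi–Shibata reduction) should then give the (S)-alcohol 5.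

**Further compounds**

F1 | step 4 | (1S)-3-(3,5-dibromo-2,4-dimethoxyphenyl)-1-(4-methoxyphenyl)propan-1-ol | COc1ccc([C@H](CCc2cc(Br)c(OC)c(Br)c2OC)O)cc1
F2 | step 4 | (2S)-6-bromo-5,7-dimethoxy-2-(4-methoxyphenyl)chromane | COc1ccc([C@@H]2CCc3c(cc(OC)c(Br)c3OC)O2)cc1
F3 | step 3 | 3,5-dibromo-2,4-dihydroxybenzaldehyde (commercial) | O=Cc1cc(Br)c(O)c(Br)c1O
F4 | step 3 | 3,5-dibromo-2,4-dimethoxybenzaldehyde | COc1c(Br)cc(C=O)c(OC)c1Br
F5 | step 3 | (E)-3-(3,5-dibromo-2,4-dimethoxyphenyl)-1-(4-methoxyphenyl)prop-2-en-1-one | COc1ccc(C(=O)/C=C/c2cc(Br)c(OC)c(Br)c2OC)cc1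
F6 | step 3 | 3-(3,5-dibromo-2,4-dimethoxyphenyl)-1-(4-methoxyphenyl)propan-1-one | COc1ccc(C(=O)CCc2cc(Br)c(OC)c(Br)c2OC)cc1
F0 | step 2 | none | none
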